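## Retrosynthetic overview

1. The C2 stereocentre is set last, by face-selective hydrogenation of the C2=C3 enol ether of a 2-phenyl-4H-chromene.
2. Both oxygen heterocycles are closed in one acid operation from an open-chain diketone: the arm ArA–CO–CH2–ArB(OH) gives the furan ring of the benzofuran, then the arm ArA(OH)–CH2CH2–CO–Ph gives the pyran ring.
3. The three-carbon arm comes from C-Michael addition of a symmetric 2-acyl-5-methoxyresorcinol to phenyl vinyl ketone; the symmetry fixes the substitution pattern of ring A.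
4. The ArA–CO–CH2–ArB bond comes from palladium-catalysed enolate α-arylation of benzyl-protected 2,6-dihydroxy-4-methoxyacetophenone with a MOM-protected bromoresorcinol made from 2,4-dihydroxy-6-methoxybenzaldehyde.
5. Ring order: both benzene rings are bought; furan and pyran rings form together in step 7; no ring is formed afterwards.

Assumption: 1 and 6 are bought as catalogue compounds (1 is otherwise one Vilsmeier–Haack formylation away from 5-methoxyresorcinol).

## Route

Step 1
Reactants: 1 2,4-dihydroxy-6-methoxybenzaldehyde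
Product: 3 5-methoxy-4-methylbenzene-1,3-diol, via benzylic alcohol 2 (not isolated)
Conditions: H2 (4 bar), 10% Pd/C, AcOH, cat. HCl, 25 °C
Reagents that add atoms: none
Why: Catalytic hydrogenation of the aldehyde to the ortho,para-dihydroxybenzylic alcohol is followed by acid-assisted benzylic C–O hydrogenolysis, which is fast on this electron-rich ring and leaves the methyl group.

Step 2
Reactants: 3 5-methoxy-4-methylbenzene-1,3-diol
Product: 4 4-bromo-5-methoxy-6-methylbenzene-1,3-diol
Conditions: NBS (1.0 equiv), CH2Cl2/THF, −78 → −30 °C, dark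
Reagents that add atoms: N-bromosuccinimide, O=C1CCC(=O)N1Br
Why: Electrophilic aromatic bromination goes, as with resorcinol and orcinol, to the carbon that is ortho to one free OH and para to the other (C6 of 3) in preference to the doubly ortho carbon between the two OH groups, and one equivalent at low temperature limits dibromination.

Step 3
Reactants: 4 4-bromo-5-methoxy-6-methylbenzene-1,3-diol
Product: 5 2-bromo-3-methoxy-1,5-bis(methoxymethoxy)-4-methylbenzene
Conditions: NaH (2.4 equiv), MOMCl (2.4 equiv), THF/DMF, 0 °C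
Reagents that add atoms: chloromethyl methyl ether, COCCl
Why: Williamson-type O-alkylation turns both phenols into base-stable, acid-labile MOM acetals, so ring B stays masked until step 7.

Step 4
Reactants: 6 1-(2,6-dihydroxy-4-methoxyphenyl)ethanone
Product: 7 1-[2,6-bis(benzyloxy)-4-methoxyphenyl]ethanone
Conditions: BnBr (2.3 equiv), K2CO3 (3 equiv), DMF, 60 °C
Reagents that add atoms: benzyl bromide, BrCc1ccccc1
Why: Williamson O-benzylation of both hydrogen-bonded phenols gives a base-stable ketone whose only acidic C–H bonds are those of the acetyl group, with protecting groups orthogonal to the MOM ethers of 5.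

Step 5
Reactants: 7 1-[2,6-bis(benzyloxy)-4-methoxyphenyl]ethanone; 5 2-bromo-3-methoxy-1,5-bis(methoxymethoxy)-4-methylbenzene
Product: 9 1-(2,6-dihydroxy-4-methoxyphenyl)-2-[2-methoxy-3-methyl-4,6-bis(methoxymethoxy)phenyl]ethanone, via bis-benzyl deoxybenzoin 8 (not isolated)
Conditions: Pd2(dba)3 (2.5 mol%), 2-dicyclohexylphosphino-2′,4′,6′-triisopropylbiphenyl (6 mol%), NaOtBu (2.2 equiv), toluene, 80 °C; then AcOH (2.3 equiv), MeOH, 10% Pd/C, H2 (1 atm), 25 °C
Reagents that add atoms: none
Why: Palladium-catalysed ketone enolate α-arylation (Buchwald–Hartwig type) with a bulky biarylphosphine joins the methyl ketone to the hindered electron-rich aryl bromide, a second arylation being blocked sterically, and hydrogenolysis of the neutralised crude mixture removes only the benzyl ethers because the MOM acetals and the chelated ketone are inert under neutral H2/Pd.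

Step 6
Reactants: 9 1-(2,6-dihydroxy-4-methoxyphenyl)-2-[2-methoxy-3-methyl-4,6-bis(methoxymethoxy)phenyl]ethanone; 10 3-chloro-1-phenylpropan-1-one
Product: 12 1-[2,6-dihydroxy-4-methoxy-3-(3-oxo-3-phenylpropyl)phenyl]-2-[2-methoxy-3-methyl-4,6-bis(methoxymethoxy)phenyl]ethanone, via phenyl vinyl ketone 11 (not isolated)
Conditions: K2CO3 (2.2 equiv), THF/H2O (1:1), 0 → 25 °C, 10 added slowly (1.0 equiv)
Reagents that add atoms: none
Why: Carbonate eliminates HCl from 10 and the resulting enone takes part in a C-selective Michael addition (phenoxide C-alkylation) of the acylresorcinol dianion, in which the two free ring carbons of 9 are equivalent by symmetry, O-adducts revert, ring B has no free phenol and the ketone α-CH2 is not deprotonated by carbonate.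

Step 7
Reactants: 12 1-[2,6-dihydroxy-4-methoxy-3-(3-oxo-3-phenylpropyl)phenyl]-2-[2-methoxy-3-methyl-4,6-bis(methoxymethoxy)phenyl]ethanone
Product: 15 8-(6-hydroxy-4-methoxy-5-methyl-1-benzofuran-2-yl)-5-methoxy-2-phenyl-4H-chromen-7-ol, via tetraphenol diketone 13 (not isolated), via benzofuran ketone 14 (not isolated)
Conditions: TsOH·H2O (0.3 equiv), MeOH (0.02 mol/L), 55 °C, argon; then solvent switch to toluene, 4 Å molecular sieves, 80 °C; product used at once
Reagents that add atoms: none
Why: Acid-catalysed methanolysis of the MOM acetals frees ring B, whose ortho-hydroxybenzyl ketone cyclodehydrates to the benzofuran, and the ring A phenol ortho to the side chain then closes onto the propiophenone carbonyl and loses water or methanol to the 4H-chromene (double cyclodehydration), each ketone having only one phenol within reach so that both new rings are regiochemically unambiguous.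

Step 8
Reactants: 15 8-(6-hydroxy-4-methoxy-5-methyl-1-benzofuran-2-yl)-5-methoxy-2-phenyl-4H-chromen-7-ol
Product: 16 (2S)-8-(6-hydroxy-4-methoxy-5-methyl-1-benzofuran-2-yl)-5-methoxy-2-phenyl-3,4-dihydro-2H-chromen-7-ol
Conditions: H2 (50 bar), [Ir(cod)(tBuPHOX)]B[3,5-(CF3)2C6H3]4 (2 mol%, ligand antipode chosen for the 2S configuration), CH2Cl2, 25 °C
Reagents that add atoms: none
Why: Iridium N,P-ligand catalysed asymmetric hydrogenation of the trisubstituted cyclic enol ether (2-aryl-4H-chromene class) adds H2 to one face of C2=C3 and so sets C2 as (S), the ligand hand that gives (2S) being assigned by chiral HPLC and sign of rotation on the first run, while the benzofuran and the phenols are not reduced.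

## Compound list

1 | 2,4-dihydroxy-6-methoxybenzaldehyde | O=Cc1c(O)cc(O)cc1OC | starting material
2 | 4-(hydroxymethyl)-5-methoxybenzene-1,3-diol | OCc1c(O)cc(O)cc1OC | intermediate
3 | 5-methoxy-4-methylbenzene-1,3-diol | Cc1c(O)cc(O)cc1OC | intermediate
4 | 4-bromo-5-methoxy-6-methylbenzene-1,3-diol | Cc1c(O)cc(O)c(Br)c1OC | intermediate
5 | 2-bromo-3-methoxy-1,5-bis(methoxymethoxy)-4-methylbenzene | COCOc1cc(OCOC)c(C)c(OC)c1Br | intermediate
6 | 1-(2,6-dihydroxy-4-methoxyphenyl)ethanone | CC(=O)c1c(O)cc(OC)cc1O | starting material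
7 | 1-[2,6-bis(benzyloxy)-4-methoxyphenyl]ethanone | CC(=O)c1c(OCc2ccccc2)cc(OC)cc1OCc1ccccc1 | intermediate
8 | 1-[2,6-bis(benzyloxy)-4-methoxyphenyl]-2-[2-methoxy-3-methyl-4,6-bis(methoxymethoxy)phenyl]ethanone | COCOc1cc(OCOC)c(C)c(OC)c1CC(=O)c1c(OCc2ccccc2)cc(OC)cc1OCc1ccccc1 | intermediate
9 | 1-(2,6-dihydroxy-4-methoxyphenyl)-2-[2-methoxy-3-methyl-4,6-bis(methoxymethoxy)phenyl]ethanone | COCOc1cc(OCOC)c(C)c(OC)c1CC(=O)c1c(O)cc(OC)cc1O | intermediate
10 | 3-chloro-1-phenylpropan-1-one | O=C(CCCl)c1ccccc1 | starting material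
11 | 1-phenylprop-2-en-1-one (phenyl vinyl ketone) | C=CC(=O)c1ccccc1 | intermediate
12 | 1-[2,6-dihydroxy-4-methoxy-3-(3-oxo-3-phenylpropyl)phenyl]-2-[2-methoxy-3-methyl-4,6-bis(methoxymethoxy)phenyl]ethanone | COCOc1cc(OCOC)c(C)c(OC)c1CC(=O)c1c(O)cc(OC)c(CCC(=O)c2ccccc2)c1O | intermediate
13 | 2-(4,6-dihydroxy-2-methoxy-3-methylphenyl)-1-[2,6-dihydroxy-4-methoxy-3-(3-oxo-3-phenylpropyl)phenyl]ethanone | COc1c(C)c(O)cc(O)c1CC(=O)c1c(O)cc(OC)c(CCC(=O)c2ccccc2)c1O | intermediate
14 | 3-[2,4-dihydroxy-3-(6-hydroxy-4-methoxy-5-methyl-1-benzofuran-2-yl)-6-methoxyphenyl]-1-phenylpropan-1-one | COc1cc(O)c(-c2cc3c(OC)c(C)c(O)cc3o2)c(O)c1CCC(=O)c1ccccc1 | intermediate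
15 | 8-(6-hydroxy-4-methoxy-5-methyl-1-benzofuran-2-yl)-5-methoxy-2-phenyl-4H-chromen-7-ol | COc1cc(O)c(-c2cc3c(OC)c(C)c(O)cc3o2)c2c1CC=C(c1ccccc1)O2 | intermediate
16 | (2S)-8-(6-hydroxy-4-methoxy-5-methyl-1-benzofuran-2-yl)-5-methoxy-2-phenyl-3,4-dihydro-2H-chromen-7-ol (CNP0000229.1) | COc1cc(O)c(-c2cc3c(OC)c(C)c(O)cc3o2)c2c1CC[C@@H](c1ccccc1)O2 | target

## Step count and risks

Total steps: 8. Longest linear sequence: 7 (steps 1, 2, 3, 5, 6, 7, 8).

The three steps most likely to fail:

**Step 5** (both coupling partners are hindered and electron-rich; the tandem hydrogenolysis may stall). Fallback: reverse the polarity of the bond-forming step. It sets out from 7 and 5. CuBr2 (EtOAc, 70 °C) converts 7 into 2-bromo-1-[2,6-bis(benzyloxy)-4-methoxyphenyl]ethanone F1. Bromine–lithium exchange on 5 (n-BuLi, THF, −78 °C) gives [2-methoxy-3-methyl-4,6-bis(methoxymethoxy)phenyl]lithium F2, which ZnBr2 turns into [2-methoxy-3-methyl-4,6-bis(methoxymethoxy)phenyl]zinc bromide F3. Nickel-catalysed Negishi coupling of F1 with F3 (NiCl2·glyme, 2,2′-bipyridine, THF, 0 °C) comes back to the route at 8, which is hydrogenolysed to 9 as in the second half of step 5.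

**Step 7** (the electron-rich 4H-chromene can disproportionate or air-oxidise during dehydration). Fallback: pass through the oxidised, crystalline flavylium salt instead of dehydrating to the neutral enol ether. It sets out from 12. HCl in MeOH (50 °C) followed by chloranil in AcOH gives 7-hydroxy-8-(6-hydroxy-4-methoxy-5-methyl-1-benzofuran-2-yl)-5-methoxy-2-phenylchromenylium chloride F4, purified by crystallisation. NaBH4 (THF/MeOH, −40 °C) delivers hydride to C4 and comes back to the route at 15, which is taken at once into step 8.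

**Step 8** (free phenols and an acid-sensitive enol ether may give low conversion or low ee). Fallback: set the centre by ketone reduction and close the ring with inversion. It sets out from 15. Aqueous HCl in THF hydrolyses the enol ether to keto-phenol 14, now isolated. Transfer hydrogenation with RuCl[(R,R)-TsDPEN](p-cymene) in HCO2H/Et3N gives (1R)-3-[2,4-dihydroxy-3-(6-hydroxy-4-methoxy-5-methyl-1-benzofuran-2-yl)-6-methoxyphenyl]-1-phenylpropan-1-ol F5. Intramolecular Mitsunobu etherification (PPh3, diisopropyl azodicarboxylate, THF, 0 °C) by the only phenol ortho to the side chain inverts the carbinol centre and comes back to the route at 16.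

## Further compounds

F1 | step 5 | 2-bromo-1-[2,6-bis(benzyloxy)-4-methoxyphenyl]ethanone | O=C(CBr)c1c(OCc2ccccc2)cc(OC)cc1OCc1ccccc1
F2 | step 5 | [2-methoxy-3-methyl-4,6-bis(methoxymethoxy)phenyl]lithium | [Li]c1c(OCOC)cc(OCOC)c(C)c1OC
F3 | step 5 | [2-methoxy-3-methyl-4,6-bis(methoxymethoxy)phenyl]zinc bromide | Br[Zn]c1c(OCOC)cc(OCOC)c(C)c1OC
F4 | step 7 | 7-hydroxy-8-(6-hydroxy-4-methoxy-5-methyl-1-benzofuran-2-yl)-5-methoxy-2-phenylchromenylium chloride | COc1cc(O)c(-c2cc3c(OC)c(C)c(O)cc3o2)c2[o+]c(-c3ccccc3)ccc12.[Cl-]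
F5 | step 8 | (1R)-3-[2,4-dihydroxy-3-(6-hydroxy-4-methoxy-5-methyl-1-benzofuran-2-yl)-6-methoxyphenyl]-1-phenylpropan-1-ol | COc1cc(O)c(-c2cc3c(OC)c(C)c(O)cc3o2)c(O)c1CC[C@@H](O)c1ccccc1
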